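free monomer 20 mM; protic impurity 6.00 mM; initiator 0.50 mM; time 8.0 min

- whether the average number of monomer units in a chain (chains begun, living or dead) reaches 8.0 by 8.0 min (yes / no)
- average number of monomer units in a chain (chains begun, living or dead) at 8.0 min

    monomer in chains + living end → free monomer + living end, rate k1*[living end] as long as [monomer in chains] is above zero (k1 = 0.83 /s)
    free monomer + initiator → living end + monomer in chains (k2 = 3.0 /M/s)
    protic impurity + free monomer → quenched substrate (k3 = 0.085 /M/s)
    2 initiator → spent initiator (k4 = 8.7 /M/s)
    free monomer + living end → monomer in chains + living end, rate k5*[living end]*[free monomer] (k5 = 82 /M/s)

Each initiator ends either as a living end, by meeting free monomer, or two at a time as spent initiator, so its balance needs one ratio: its use by free monomer over its use by itself, at the charge.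

ratio of the two uses: 6.90
share of initiator that begins chains (ratio times the logarithm of one plus its inverse, free monomer held at its charge): 93.4 %

The first rung is initiation: with free monomer held at its charge, initiator has a half-life of 0.193 min by this path, shorter than the 1.92 min for self-destruction. Each living end then adds free monomer and gives it back, and these two steps balance at the standing fraction, the constant of return over the constant of addition, taken as a fraction of the free monomer charged (the equilibrium monomer concentration):

standing fraction: 50.6 %

Free monomer nears that level with a half-life of 0.302 min. The last rung is protic impurity, whose half-life at the standing level is 13.4 min, which is longer than the run. Free monomer is resupplied faster than impurity takes it, so what is quenched comes out of the chains: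

quenched, as a fraction of the monomer charge: 10.1 %
left in chains: 39.2 %
length: 16.8
reaches 8.0: yes

The forecast gave yes and 16.4, on the grounds that "Impurity slowly drains free monomer, and the chains feed it back." The simulation gives yes and 16.8, with the wanted length reached at 0.280 min.

In this flask, initiation and chain growth ran first: by 0.800 min initiator was down to 8.37 % of its charge, living ends stood at 0.423 mM and free monomer at 63.6 %. Free monomer stood at 50.1 % at 4.00 min and 50.2 % at 8.00 min, near the standing 50.6 %, while quenched substrate grew from 6.30 % to 10.7 % and monomer in chains fell from 43.6 % to 39.2 %. At 80.0 min, the standing fraction and the quenched 29.5 % leave 19.9 % for the chains, and the flask holds 19.9 % there.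

All constants were set for the occasion, and the outcome is calculated.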